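Its constants were set for the occasion; the run is a simulation.

A small charge of protic impurity competes with the nucleophile for the electrophile, and three flasks differ in nucleophile.

| flask | electrophile | nucleophile | protic impurity | solid base | time |
|---|---|---|---|---|---|
| larch | 0.019 M | 1.50 equiv | 9.50 mM | 1.20 equiv | 2.5 min |
| alder | 0.019 M | 2.20 equiv | 9.50 mM | 1.20 equiv | 2.5 min |
| oak | 0.019 M | 3.40 equiv | 9.50 mM | 1.20 equiv | 2.5 min |

    electrophile + nucleophile → acid set free + target (k1 = 0.083 /M/s)
    acid set free + free base ⇌ salt of the base, settled at all times (K2 = 3500 /M)
    solid base ⇌ free base, rate k3*(cs3 - [free base]) while solid is left; crystals form when [free base] > cs3 (cs3 = 1.4 mM, k3 = 0.0027 /s)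
    electrophile + protic impurity → quenched substrate (k4 = 0.38 /M/s)
    nucleophile + acid set free ⇌ protonated nucleophile, settled at all times (K5 = 11000 /M)

- solid base is a solid; its amount is given per volume of the solution
- at the start none of the solid base is in solution
- run time (larch): 2.5 min

- part of the electrophile that has reacted at the end, larch
- part of the electrophile that has reacted at the end, alder
- part of the electrophile that has reacted at the end, oak
- what raising the equivalents of nucleophile from its lowest to its highest value here does to the part of the electrophile that has reacted (changes below 5 percentage points count as none) (it rises / no change / it falls)

Electrophile has two exits, so it falls pseudo-first-order at a pace: the coupling constant times [nucleophile] plus the quench constant times [protic impurity]. Nucleophile also binds the acid set free, since 310 for it at the start exceeds 4.90 for free base at its solubility. So each target costs two nucleophiles.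

In larch the charged levels give a pace of 0.359 /min, and over the run a first answer of 59.2%. At the charged levels, 39.6% of that couples, which reckons to 4.45 mM of target and 6.79 mM of quenched substrate. But the levels fall. Reckoned between the charge and this first answer, at two nucleophiles per target, the midway estimate for larch is 24.0 mM for [nucleophile] and 6.10 mM for [protic impurity]. Put back, these give 0.259 /min, the midway pace, and the estimate for larch becomes 47.7%. From charged paces of 0.425 /min and 0.538 /min, the same round gives 55.3% for alder and 66.0% for oak.

The forecast gives 48.4%, 55.4% and 65.4%, and says of the trend: it rises. Its ground: “Each target therefore costs two nucleophiles”.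

The simulation gives 48.2%, 55.3% and 65.4%: it rises, by 17 percentage points.

By the end, larch has lost twice as much free nucleophile as it has made target. Larch has not come to rest at the end of the run. The end levels in larch give a pace of 0.202 /min, slower than the midway 0.259 /min, and at that pace a half-life of 3.43 min, longer than the run. A neighbour of larch with 0.024 M of protic impurity has a charged pace of 0.689 /min. One round gives 73.5%, and that flask gives 72.3%. At 25.0 min larch has used 94.7% of its electrophile, with target at 49.2% and quenched substrate at 45.5% of the electrophile charged.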